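If I want the rate of this flask, I count catalyst rounds. The round time is the catalyst charge over the rate of making product, and I add up its waits.

all flasks: free catalyst 2.5 mM

| run | substrate | reagent | added ligand | remark |
|---|---|---|---|---|
| alpha | 0.10 M | 0.080 M | 7.4 mM | run made earlier |
| zeta | 0.10 M | 0.080 M | 16 mM | run made earlier |
| eta | 0.050 M | 0.080 M | 11 mM | run made earlier |
| flask | 0.10 M | 0.0800 M | 11 mM |  |

| run | time / min | product / % | substrate / % |
|---|---|---|---|
| alpha | 6.00 | 51.8 | 47.2 |
| alpha | 12.0 | 74.0 | 25.6 |
| alpha | 15.0 | 78.1 | 20.2 |
| alpha | 25.0 | 79.9 | 17.7 |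
| alpha | 30.0 | 80.2 | 17.6 |
| alpha | 40.0 | 80.3 | 17.4 |
| zeta | 6.00 | 44.0 | 54.6 |
| zeta | 12.0 | 64.3 | 34.7 |
| zeta | 15.0 | 70.8 | 28.1 |
| zeta | 25.0 | 79.4 | 18.3 |
| zeta | 30.0 | 79.6 | 18.2 |
| zeta | 40.0 | 79.7 | 18.1 |
| eta | 4.00 | 49.4 | 49.2 |
| eta | 10.0 | 77.8 | 21.5 |
| eta | 20.0 | 94.8 | 5.7 |
| eta | 30.0 | 99.2 | 1.3 |
| eta | 40.0 | 99.3 | 0.6 |

(each reading ± 0.3 percentage points)

- factor on the rate of making product when 30% of the substrate are converted if reagent is charged twice over
- factor on the rate when 30% of the substrate are converted if free catalyst is charged at 25 mM instead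

- the numbers in the tables scatter with a standard deviation of 0.3 percentage points
- reactions considered so far: released group -> by-product carried off; substrate + free catalyst -> catalyst intermediate A; catalyst intermediate B -> catalyst intermediate C; catalyst intermediate C <-> released group + catalyst intermediate D; reagent + catalyst intermediate A -> catalyst intermediate B; free catalyst + added ligand <-> idle complex; catalyst intermediate D -> free catalyst + product
- no earlier run changes the charge of free catalyst; that part of a forecast is a guess
- no earlier run changes the charge of reagent; that part of a forecast is a guess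

First I take the substrate wait alone. Late in eta, reagent is plentiful and the substrate decays as a pseudo-first-order tail. Between 20.0 min and 30.0 min that gives the clearing constant, rate per unit of c(substrate), 0.148 /min. Eta holds the flask's ligand, 11 mM, so the ligand needs no term of its own. At 30% conversion c(substrate) is 70.0 mM, so the wait is 0.242 min.

Then I add reagent. Alpha stops near 80.3%, and c(reagent) over c(substrate) is 80.0%, so reagent is the limiting reagent. Between 12.0 min and 15.0 min alpha's round takes 1.83 min, at mean c(substrate) 22.9 mM and c(reagent) 3.95 mM. I take off the substrate wait, though alpha holds less ligand. This leaves 1.09 min, a reagent constant of 0.580 /min.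

At 30% c(reagent) is 50.0 mM, so the round takes 0.328 min. Doubled reagent shortens it to 0.275 min, a factor of 1.19. Eta tests the sum: between 4.00 min and 10.0 min it predicts 2.39 mM/min, and the readings give 2.37 mM/min. For the catalyst question I reckon just the charge ratio, 10.0.

The forecast gives 1.18, slightly below my factor, and 14.5, above my ratio, on the ground that “the 11 mM ligand is swamped”.

The flask gives 1.17 and 13.7.

    released group → by-product carried off (k = 6.00 × 10⁻⁴ /s)
    substrate + free catalyst → catalyst intermediate A (k = 3.30 /M/s)
    catalyst intermediate B → catalyst intermediate C (k = 10.0 /s)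
    catalyst intermediate C ⇌ released group + catalyst intermediate D (K = 5.40 M, k = 1.30 /s)
    reagent + catalyst intermediate A → catalyst intermediate B (k = 5.40 /M/s)
    free catalyst + added ligand ⇌ idle complex (K = 270 /M, k = 0.680 /M/s)
    catalyst intermediate D → free catalyst + product (k = 0.180 /s)

At 4.00 min the flask holds c(substrate) 62.4 mM and c(reagent) 42.9 mM; my two constants give 6.73 mM/min, while catalyst intermediate D, 25.0% of the catalyst, makes product at 6.75 mM/min. By 20.0 min reagent stands at 0.713% of its charge and product at 79.4%, and at 40.0 min reagent is 0%, with 97.5% of the catalyst in the resting state, catalyst intermediate A.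

The earlier runs and the new flask stem from a simulated flask for an exercise, and the scatter is random.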